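**Unknown constants.** I had no constant for the enzyme, neither its rate of death nor its Michaelis constant, but the suspects let me do without the first. If enzyme dies at first order and the making of target is proportional to enzyme, the enzyme lost per starting material converted depends on c(starting material), not on c(enzyme). So each conversion has a price in enzyme, and the rate at a given conversion follows the charge minus that price.

| flask | starting material | enzyme | remark |
|---|---|---|---|
| maple | 5 mM | 0.01 mol% | run made earlier |
| larch | 7.5 mM | 0.01 mol% | run made earlier |
| birch | 10 mM | 0.015 mol% | run made earlier |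
| flask | 10 mM | 0.01 mol% |  |

| run | time / h | target / % | starting material / % |
|---|---|---|---|
| maple | 3.00 | 27.4 | 72.2 |
| maple | 6.00 | 29.8 | 70.2 |
| maple | 12.0 | 30.7 | 70.1 |
| maple | 25.0 | 30.2 | 69.6 |
| maple | 40.0 | 30.7 | 69.8 |
| larch | 3.00 | 34.4 | 65.5 |
| larch | 6.00 | 36.6 | 63.4 |
| larch | 12.0 | 36.9 | 62.9 |
| larch | 25.0 | 36.9 | 63.0 |
| larch | 40.0 | 36.8 | 62.7 |
| birch | 4.00 | 56.8 | 42.8 |
| birch | 10.0 | 58.8 | 40.9 |
| birch | 20.0 | 59.0 | 41.0 |
| birch | 30.0 | 58.9 | 40.9 |
| birch | 40.0 | 59.0 | 41.5 |

(readings scatter by 0.3 percentage points)

- the analysis behind the earlier runs scatters by 0.3 percentage points, standard deviation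
- on the list of suspects stand: enzyme -> spent catalyst; starting material + enzyme -> target + enzyme

- factor on the rate of making target when 20% of the starting material are converted if enzyme is charged twice over
- factor on the rate when 20% of the starting material are converted if enzyme is charged at 0.05 mol% instead

**The bracket.** The birch run began at the flask's 10 mM and levelled at 59.0% target, so its 0.00150 mM paid for that whole way. With a constant rate per enzyme, the price would rise in step with conversion, giving 5.08 × 10⁻⁴ mM for 20%. With a rate proportional to c(starting material), it would rise with the logarithm, giving 3.75 × 10⁻⁴ mM. The flask holds 0.00100 mM, so these two estimates put the factor for doubling between 2.60 and 3.03, and the factor for 0.05 mol% between 7.40 and 9.14.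

**Going round.** The ends of maple and birch gave a Michaelis constant of 6.21 mM, a reading carrying the scatter of 0.3 percentage points. Put back, it set the price, the enzyme lost on the way to 20% in the flask, at 4.44 × 10⁻⁴ mM, so I reckoned 2.80 and 8.20. The forecast said 2.78 and 8.1, holding that “Enzyme lost depends only on the conversion reached”. Each figure is higher than its lower bound and lower than its upper bound.

**The flask.** The flask gave 2.78 and 8.13.

    enzyme → spent catalyst (k = 0.795 h⁻¹)
    starting material + enzyme → target + enzyme, rate k2*[starting material]*[enzyme]/(1 + ([starting material]/Km2)) (7.51 mM, k = 8.87 × 10⁵ L mol⁻¹ h⁻¹)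

The flask reached 20% at 0.726 h, earlier than the 0.87 h half-life of its enzyme, and half of its making of target up to 3.00 d was done by 0.791 h. That time stands to the half-life as 0.909, and at 3.00 d the flask held enzyme at 0% and starting material at 58% of their charges. My price, a reading, is 44.4% of the flask's charge of enzyme, and at 20% spent catalyst made up 43.9% of the flask's catalyst. With 0.05 mol% charged, the same price is 8.88% of the charge, and spent catalyst made up 8.77% of the catalyst at that conversion.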